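**Plan**

- Numbering is that of the dihydrocoumarin (O1, C2=O, C3, C4, C4a, C5–C8, C8a). Ring A carries oxygen only at C7 and C8a and carbon only at C4a and C6, which is the pattern of a 4,6-disubstituted cyclohexane-1,3-dione with its carbonyl carbons at C7 and C8a.
- Retrosynthesis: the lactone bond O1–C2 is opened, ring A is taken back to that dione, and the dione is cut at C5–C6 and C8–C8a. This gives an acetoacetate-type donor (C6, C7, C8 and the arylethyl chain) and a chiral 2-methylidene glutarate (C2, C3, C4, C4a, C5, C8a and the catechol ring B).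
- Forward: the glutarate is built first, ring A is grown on it as the cyclohexanedione by a Michael–Claisen annulation and then aromatised, the lactone ring is closed on the C8a hydroxyl, and the benzyl ethers are removed last.
- Stereochemistry: C4, the only stereocentre, comes from an iminium-catalysed malonate addition to a cinnamaldehyde. It is never alpha to a carbonyl afterwards, and it meets strong base only once it is no longer allylic.

Key step: step 8

Remark: the (R)-diarylprolinol silyl ether is assumed to follow its usual iminium shielding model, which leads to (S)-5; if the sense were opposite, the (S)-catalyst would be used.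

**Route**

Step 1
Reactants: 1 3,4-bis(benzyloxy)benzaldehyde; 2 (triphenylphosphoranylidene)acetaldehyde
Product: 3 (2E)-3-[3,4-bis(benzyloxy)phenyl]prop-2-enal
Conditions: 2 (1.2 equiv), toluene, 80 °C
Reagents that add atoms: none
Why: Wittig olefination with a formyl-stabilised ylide, which should stop at the two-carbon homologue and give the E enal as stabilised ylides do.

Step 2
Reactants: 3 (2E)-3-[3,4-bis(benzyloxy)phenyl]prop-2-enal; 4 dimethyl malonate
Product: 5 dimethyl 2-{(1S)-1-[3,4-bis(benzyloxy)phenyl]-3-oxopropyl}propanedioate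
Conditions: (R)-2-{bis[3,5-bis(trifluoromethyl)phenyl][(trimethylsilyl)oxy]methyl}pyrrolidine (10 mol %), EtOH, 0 °C
Reagents that add atoms: none
Why: Iminium-catalysed asymmetric Michael addition of a malonate to an enal; the diaryl(silyloxy)methyl group shields one face of the E iminium ion, so the malonate should add to the open face of the beta carbon and set the future C4 (S in 5, the same spatial arrangement as R in the target).

Step 3
Reactants: 5 dimethyl 2-{(1S)-1-[3,4-bis(benzyloxy)phenyl]-3-oxopropyl}propanedioate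
Product: 6 (3S)-3-[3,4-bis(benzyloxy)phenyl]-5-methoxy-4-(methoxycarbonyl)-5-oxopentanoic acid
Conditions: NaClO2, NaH2PO4, 2-methylbut-2-ene, t-BuOH–H2O, 0 °C to rt
Reagents that add atoms: sodium chlorite, [Na+].[O-]Cl=O
Why: Pinnick oxidation of the aldehyde under buffered conditions that leave the malonate, the benzyl ethers and the non-enolisable stereocentre alone, the alkene keeping hypochlorite away from the electron-rich ring.

Step 4
Reactants: 6 (3S)-3-[3,4-bis(benzyloxy)phenyl]-5-methoxy-4-(methoxycarbonyl)-5-oxopentanoic acid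
Product: 7 3-tert-butyl 1,1-dimethyl (2S)-2-[3,4-bis(benzyloxy)phenyl]propane-1,1,3-tricarboxylate
Conditions: tert-butyl 2,2,2-trichloroacetimidate (2 equiv), CH2Cl2–cyclohexane, rt
Reagents that add atoms: tert-butyl 2,2,2-trichloroacetimidate, CC(C)(C)OC(=N)C(Cl)(Cl)Cl
Why: tert-Butylation of a carboxylic acid by the trichloroacetimidate, which the substrate acid itself activates, giving an ester that should ignore the bases of the following steps.

Step 5
Reactants: 7 3-tert-butyl 1,1-dimethyl (2S)-2-[3,4-bis(benzyloxy)phenyl]propane-1,1,3-tricarboxylate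
Product: 8 (3S)-3-[3,4-bis(benzyloxy)phenyl]-5-tert-butoxy-2-(methoxycarbonyl)-5-oxopentanoic acid (both C2 epimers)
Conditions: KOH (1.05 equiv), THF–H2O, 0 °C; then 1 M HCl to pH 3, 0 °C
Reagents that add atoms: potassium hydroxide, [K+].[OH-]
Why: Selective monosaponification of a geminal diester, in which the first carboxylate shuts down attack on its neighbour and the tert-butyl ester is inert to cold hydroxide.

Step 6
Reactants: 8 (3S)-3-[3,4-bis(benzyloxy)phenyl]-5-tert-butoxy-2-(methoxycarbonyl)-5-oxopentanoic acid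
Product: 9 5-tert-butyl 1-methyl (3R)-3-[3,4-bis(benzyloxy)phenyl]-2-methylidenepentanedioate
Conditions: paraformaldehyde (3 equiv), Et2NH (1.5 equiv), EtOAc, reflux
Reagents that add atoms: formaldehyde (as paraformaldehyde), C=O
Why: Mannich reaction of the malonic half-ester followed by decarboxylative loss of the amine, the standard malonate route to 2-substituted acrylates; the amine is too weak a base to remove the allylic, benzylic hydrogen at the stereocentre.

Step 7
Reactants: 10 tert-butyl acetoacetate; 11 4-(2-bromoethyl)-1,2-dimethoxybenzene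
Product: 12 tert-butyl 2-acetyl-4-(3,4-dimethoxyphenyl)butanoate (racemic)
Conditions: 10 (1.5 equiv), NaH (1.4 equiv), THF–DMF, 0 °C; then 11, NaI (10 mol %), 60 °C
Reagents that add atoms: none
Why: Acetoacetic ester C-alkylation with a primary bromide under iodide catalysis, excess acetoacetate suppressing dialkylation.

Step 8
Reactants: 9 5-tert-butyl 1-methyl (3R)-3-[3,4-bis(benzyloxy)phenyl]-2-methylidenepentanedioate; 12 tert-butyl 2-acetyl-4-(3,4-dimethoxyphenyl)butanoate
Product: 14 tert-butyl 5-{(1S)-1-[3,4-bis(benzyloxy)phenyl]-3-tert-butoxy-3-oxopropyl}-1-[2-(3,4-dimethoxyphenyl)ethyl]-2,4-dioxocyclohexane-1-carboxylate (both ring epimers), via Michael adduct 13 (not isolated)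
Conditions: 12 (1.2 equiv), KOtBu (0.2 equiv), THF, 0 °C, slow addition of 9, then rt; then KOtBu (2.2 equiv), 0 °C to rt; cold 1 M HCl
Reagents that add atoms: none
Why: With catalytic KOtBu the only base in solution is the potassium enolate of 12, which should add through its tertiary carbon to the methylene terminus of 9 (C5–C6) and be regenerated by proton transfer from more 12 to give 13; excess KOtBu then enolises the acetyl methyl group, and this enolate attacks the methyl ester (C8–C8a) with loss of methoxide, immediate deprotonation of the acidic C8 of the dione making the sequence irreversible. The closest known reactions are the acetoacetate–acrylate synthesis of 4-alkoxycarbonylcyclohexane-1,3-diones and the consecutive Michael–Claisen annulation of methyl ketones with acrylates. Ring A closes in a 6-exo-trig (enolexo) Claisen step, whereas attack on either tert-butyl ester would need a four- or eight-membered ring and a poorer leaving group. No lasting stereocentre is made: ring C1 and C5 of 14 form as mixtures and both become sp2 on aromatisation, while the side-chain centre is carried through unchanged (S in 14 only because the CIP priorities change). The step needs regiocontrol of both bond formations and integrity of the allylic, benzylic centre of 9: the tert-butoxycarbonyl group makes the internal carbon the only nucleophile of the Michael stage and leaves the methyl group as the only enolisable ketone position for the Claisen stage, and 9 meets nothing more basic than a beta-keto ester enolate before its double bond is consumed, after which that hydrogen is no longer allylic.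

Step 9
Reactants: 14 tert-butyl 5-{(1S)-1-[3,4-bis(benzyloxy)phenyl]-3-tert-butoxy-3-oxopropyl}-1-[2-(3,4-dimethoxyphenyl)ethyl]-2,4-dioxocyclohexane-1-carboxylate
Product: 16 (3S)-3-[3,4-bis(benzyloxy)phenyl]-3-{5-[2-(3,4-dimethoxyphenyl)ethyl]-2,4-dioxocyclohexyl}propanoic acid (both ring epimers), via keto diacid 15 (not isolated)
Conditions: CF3CO2H–CH2Cl2 (1:4), 0 °C to rt; evaporate; toluene, 60 °C
Reagents that add atoms: none
Why: Acidolysis of both tert-butyl esters with loss of isobutene, then thermal decarboxylation of the beta-keto acid at C6; benzyl aryl ethers, methyl ethers and the stereocentre (beta to every carbonyl) should survive short exposure to dilute acid.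

Step 10
Reactants: 16 (3S)-3-[3,4-bis(benzyloxy)phenyl]-3-{5-[2-(3,4-dimethoxyphenyl)ethyl]-2,4-dioxocyclohexyl}propanoic acid
Product: 18 (4R)-4-[3,4-bis(benzyloxy)phenyl]-6-[2-(3,4-dimethoxyphenyl)ethyl]-7-hydroxy-3,4-dihydro-2H-1-benzopyran-2-one, via resorcinol acid 17 (not isolated)
Conditions: Pd(O2CCF3)2 (5 mol %), 2-(dimethylamino)pyridine (10 mol %), TsOH·H2O (20 mol %), O2 (1 atm), DMSO, 80 °C; then TsOH (cat.), toluene, 80 °C, 4 Å sieves
Reagents that add atoms: none
Why: Aerobic palladium-catalysed dehydrogenation of a cyclic ketone to a phenol: a palladium enolate at C6 or C4a should undergo beta-hydride elimination into the ring, the ene-dione tautomerises to the 4,6-disubstituted resorcinol and O2 reoxidises the metal; the acid present then closes the six-membered lactone on the C8a hydroxyl, the only phenol within reach of the carboxyl group.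

Step 11
Reactants: 18 (4R)-4-[3,4-bis(benzyloxy)phenyl]-6-[2-(3,4-dimethoxyphenyl)ethyl]-7-hydroxy-3,4-dihydro-2H-1-benzopyran-2-one
Product: 19 (4R)-4-(3,4-dihydroxyphenyl)-6-[2-(3,4-dimethoxyphenyl)ethyl]-7-hydroxy-3,4-dihydro-2H-1-benzopyran-2-one (CNP0376539.1)
Conditions: H2 (1 atm), 10% Pd on carbon, EtOAc, rt
Reagents that add atoms: none
Why: Hydrogenolysis of the two benzyl aryl ethers under neutral conditions, to which the aryl lactone, the methyl ethers and the C4–aryl bonds are inert.

**Compound list**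

1 | 3,4-bis(benzyloxy)benzaldehyde | O=Cc1ccc(OCc2ccccc2)c(OCc2ccccc2)c1 | starting material
2 | (triphenylphosphoranylidene)acetaldehyde | O=CC=P(c1ccccc1)(c1ccccc1)c1ccccc1 | starting material
3 | (2E)-3-[3,4-bis(benzyloxy)phenyl]prop-2-enal | O=C/C=C/c1ccc(OCc2ccccc2)c(OCc2ccccc2)c1 | intermediate
4 | dimethyl malonate | COC(=O)CC(=O)OC | starting material
5 | dimethyl 2-{(1S)-1-[3,4-bis(benzyloxy)phenyl]-3-oxopropyl}propanedioate | O=CC[C@@H](C(C(=O)OC)C(=O)OC)c1ccc(OCc2ccccc2)c(OCc2ccccc2)c1 | intermediate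
6 | (3S)-3-[3,4-bis(benzyloxy)phenyl]-5-methoxy-4-(methoxycarbonyl)-5-oxopentanoic acid | OC(=O)C[C@@H](C(C(=O)OC)C(=O)OC)c1ccc(OCc2ccccc2)c(OCc2ccccc2)c1 | intermediate
7 | 3-tert-butyl 1,1-dimethyl (2S)-2-[3,4-bis(benzyloxy)phenyl]propane-1,1,3-tricarboxylate | CC(C)(C)OC(=O)C[C@@H](C(C(=O)OC)C(=O)OC)c1ccc(OCc2ccccc2)c(OCc2ccccc2)c1 | intermediate
8 | (3S)-3-[3,4-bis(benzyloxy)phenyl]-5-tert-butoxy-2-(methoxycarbonyl)-5-oxopentanoic acid, both C2 epimers | CC(C)(C)OC(=O)C[C@@H](C(C(=O)O)C(=O)OC)c1ccc(OCc2ccccc2)c(OCc2ccccc2)c1 | intermediate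
9 | 5-tert-butyl 1-methyl (3R)-3-[3,4-bis(benzyloxy)phenyl]-2-methylidenepentanedioate | CC(C)(C)OC(=O)C[C@@H](C(=C)C(=O)OC)c1ccc(OCc2ccccc2)c(OCc2ccccc2)c1 | intermediate
10 | tert-butyl acetoacetate | CC(=O)CC(=O)OC(C)(C)C | starting material
11 | 4-(2-bromoethyl)-1,2-dimethoxybenzene | COc1ccc(CCBr)cc1OC | starting material
12 | tert-butyl 2-acetyl-4-(3,4-dimethoxyphenyl)butanoate, racemic | CC(=O)C(CCc1ccc(OC)c(OC)c1)C(=O)OC(C)(C)C | intermediate
13 | 1,5-di-tert-butyl 3-methyl (2S)-5-acetyl-2-[3,4-bis(benzyloxy)phenyl]-7-(3,4-dimethoxyphenyl)heptane-1,3,5-tricarboxylate, mixture at C3 and C5 | CC(C)(C)OC(=O)C[C@@H](C(C(=O)OC)CC(CCc1ccc(OC)c(OC)c1)(C(C)=O)C(=O)OC(C)(C)C)c1ccc(OCc2ccccc2)c(OCc2ccccc2)c1 | intermediate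
14 | tert-butyl 5-{(1S)-1-[3,4-bis(benzyloxy)phenyl]-3-tert-butoxy-3-oxopropyl}-1-[2-(3,4-dimethoxyphenyl)ethyl]-2,4-dioxocyclohexane-1-carboxylate, mixture at ring C1 and C5 | CC(C)(C)OC(=O)C[C@@H](C1CC(CCc2ccc(OC)c(OC)c2)(C(=O)OC(C)(C)C)C(=O)CC1=O)c1ccc(OCc2ccccc2)c(OCc2ccccc2)c1 | intermediate
15 | 5-{(1S)-1-[3,4-bis(benzyloxy)phenyl]-2-carboxyethyl}-1-[2-(3,4-dimethoxyphenyl)ethyl]-2,4-dioxocyclohexane-1-carboxylic acid | OC(=O)C[C@@H](C1CC(CCc2ccc(OC)c(OC)c2)(C(=O)O)C(=O)CC1=O)c1ccc(OCc2ccccc2)c(OCc2ccccc2)c1 | intermediate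
16 | (3S)-3-[3,4-bis(benzyloxy)phenyl]-3-{5-[2-(3,4-dimethoxyphenyl)ethyl]-2,4-dioxocyclohexyl}propanoic acid, mixture at the two ring CH carbons | OC(=O)C[C@@H](C1CC(CCc2ccc(OC)c(OC)c2)C(=O)CC1=O)c1ccc(OCc2ccccc2)c(OCc2ccccc2)c1 | intermediate
17 | (3R)-3-[3,4-bis(benzyloxy)phenyl]-3-{5-[2-(3,4-dimethoxyphenyl)ethyl]-2,4-dihydroxyphenyl}propanoic acid | OC(=O)C[C@@H](c1cc(CCc2ccc(OC)c(OC)c2)c(O)cc1O)c1ccc(OCc2ccccc2)c(OCc2ccccc2)c1 | intermediate
18 | (4R)-4-[3,4-bis(benzyloxy)phenyl]-6-[2-(3,4-dimethoxyphenyl)ethyl]-7-hydroxy-3,4-dihydro-2H-1-benzopyran-2-one | COc1ccc(CCc2cc3c(cc2O)OC(=O)C[C@@H]3c2ccc(OCc4ccccc4)c(OCc4ccccc4)c2)cc1OC | intermediate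
19 | (4R)-4-(3,4-dihydroxyphenyl)-6-[2-(3,4-dimethoxyphenyl)ethyl]-7-hydroxy-3,4-dihydro-2H-1-benzopyran-2-one | COc1ccc(CCc2cc3c(cc2O)OC(=O)C[C@@H]3c2ccc(O)c(O)c2)cc1OC | target

**Step count**

Total: 11 steps. Longest linear sequence: 10 steps (steps 1–6, then 8–11); step 7 is the one-step side branch.

**Steps most likely to fail**

Step 8. The conjugate addition of a tertiary enolate to an alpha-branched acrylate may be too slow, so that loss of the acetyl group by retro-Claisen cleavage or oligomerisation of 9 takes over. The fallback sets out from 12 and 9 and uses the unactivated ketone instead. Compound 12 is dealkoxycarbonylated (CF3CO2H, then heat) to 5-(3,4-dimethoxyphenyl)pentan-2-one F1. F1 is pre-enolised with KOtBu in THF at −10 °C so that the internal, thermodynamic enolate predominates, and 9 is added slowly; Michael addition and Claisen closure then follow in one flask, as in the consecutive Michael–Claisen annulation of methyl ketones with acrylates. This should give tert-butyl (3S)-3-[3,4-bis(benzyloxy)phenyl]-3-{5-[2-(3,4-dimethoxyphenyl)ethyl]-2,4-dioxocyclohexyl}propanoate F2. CF3CO2H cleaves its tert-butyl ester and the route is rejoined at 16.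

Step 10. Beta-hydride elimination from a C4a palladium enolate may go toward the exocyclic C4–H instead of into the ring, which would erode the configuration at C4 through an alkylidene intermediate; the catalyst may also stall on the strongly enolised dione. The fallback brings the missing unsaturation in with the donor, at C6 and away from C4, and sets out from 11 and 9. Alkylation of 1-(phenylsulfanyl)propan-2-one with 11 (NaH, THF) gives 5-(3,4-dimethoxyphenyl)-3-(phenylsulfanyl)pentan-2-one F3. Its KOtBu-mediated Michael–Claisen annulation with 9 gives tert-butyl (3S)-3-[3,4-bis(benzyloxy)phenyl]-3-{5-[2-(3,4-dimethoxyphenyl)ethyl]-2,4-dioxo-5-(phenylsulfanyl)cyclohexyl}propanoate F4. Oxidation with mCPBA (1 equiv, −78 °C) gives the corresponding sulfoxide, tert-butyl (3S)-3-[3,4-bis(benzyloxy)phenyl]-3-{5-[2-(3,4-dimethoxyphenyl)ethyl]-2,4-dioxo-5-(phenylsulfinyl)cyclohexyl}propanoate F5. Thermal syn-elimination of F5 (toluene, 80 °C) can place the new double bond only at C6, and tautomerisation gives tert-butyl (3R)-3-[3,4-bis(benzyloxy)phenyl]-3-{5-[2-(3,4-dimethoxyphenyl)ethyl]-2,4-dihydroxyphenyl}propanoate F6. CF3CO2H cleaves the ester and lactonises, rejoining the route at 18.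

Step 2. Reversible malonate addition and slow iminium formation with the electron-rich enal may erode the enantiomeric purity. The fallback sets out from 1 and uses a chiral Lewis acid on a malonate acceptor instead. Knoevenagel condensation of 1 with 4 (piperidine, AcOH, toluene, water removal) gives dimethyl 2-{[3,4-bis(benzyloxy)phenyl]methylidene}propanedioate F7. Mukaiyama–Michael addition of 1-(tert-butylsulfanyl)-1-[(trimethylsilyl)oxy]ethene, catalysed by Cu(SbF6)2 (divalent copper) with the tert-butyl bis(oxazoline) ligand enantiomer that delivers the S adduct, gives dimethyl 2-{(1S)-1-[3,4-bis(benzyloxy)phenyl]-3-(tert-butylsulfanyl)-3-oxopropyl}propanedioate F8. Silver-assisted hydrolysis of the thioester (AgO2CCF3, aqueous THF) rejoins the route at 6.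

**Further compounds**

F1 | step 8 | 5-(3,4-dimethoxyphenyl)pentan-2-one | CC(=O)CCCc1ccc(OC)c(OC)c1
F2 | step 8 | tert-butyl (3S)-3-[3,4-bis(benzyloxy)phenyl]-3-{5-[2-(3,4-dimethoxyphenyl)ethyl]-2,4-dioxocyclohexyl}propanoate | CC(C)(C)OC(=O)C[C@@H](C1CC(CCc2ccc(OC)c(OC)c2)C(=O)CC1=O)c1ccc(OCc2ccccc2)c(OCc2ccccc2)c1
F3 | step 10 | 5-(3,4-dimethoxyphenyl)-3-(phenylsulfanyl)pentan-2-one | CC(=O)C(CCc1ccc(OC)c(OC)c1)Sc1ccccc1
F4 | step 10 | tert-butyl (3S)-3-[3,4-bis(benzyloxy)phenyl]-3-{5-[2-(3,4-dimethoxyphenyl)ethyl]-2,4-dioxo-5-(phenylsulfanyl)cyclohexyl}propanoate | CC(C)(C)OC(=O)C[C@@H](C1CC(CCc2ccc(OC)c(OC)c2)(Sc2ccccc2)C(=O)CC1=O)c1ccc(OCc2ccccc2)c(OCc2ccccc2)c1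
F5 | step 10 | tert-butyl (3S)-3-[3,4-bis(benzyloxy)phenyl]-3-{5-[2-(3,4-dimethoxyphenyl)ethyl]-2,4-dioxo-5-(phenylsulfinyl)cyclohexyl}propanoate | CC(C)(C)OC(=O)C[C@@H](C1CC(CCc2ccc(OC)c(OC)c2)(S(=O)c2ccccc2)C(=O)CC1=O)c1ccc(OCc2ccccc2)c(OCc2ccccc2)c1
F6 | step 10 | tert-butyl (3R)-3-[3,4-bis(benzyloxy)phenyl]-3-{5-[2-(3,4-dimethoxyphenyl)ethyl]-2,4-dihydroxyphenyl}propanoate | CC(C)(C)OC(=O)C[C@@H](c1cc(CCc2ccc(OC)c(OC)c2)c(O)cc1O)c1ccc(OCc2ccccc2)c(OCc2ccccc2)c1
F7 | step 2 | dimethyl 2-{[3,4-bis(benzyloxy)phenyl]methylidene}propanedioate | COC(=O)C(=Cc1ccc(OCc2ccccc2)c(OCc2ccccc2)c1)C(=O)OC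
F8 | step 2 | dimethyl 2-{(1S)-1-[3,4-bis(benzyloxy)phenyl]-3-(tert-butylsulfanyl)-3-oxopropyl}propanedioate | CC(C)(C)SC(=O)C[C@@H](C(C(=O)OC)C(=O)OC)c1ccc(OCc2ccccc2)c(OCc2ccccc2)c1
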